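**Plan**
Retrosynthesis: cut C4–C4a (ring C, Friedel–Crafts acylation), then C8–C1'' (Negishi coupling), then O1–C2 (Mitsunobu etherification); the acid carbon comes from a vinyl group and the C10 chain from a limonene-derived acid, each by loss of one carbon.
Enabling feature: the ketone carbon C4 of ring C is bonded to C4a of ring A, and O1 has only two ortho carbons, C8 (taken by the C10 chain) and C4a (free), so a three-carbon acid hung on O1 can acylate C4a and nothing else.
Forward, fragments: (R)-limonene gives the C10 iodide 8 (steps 1–4); phloroglucinol gives iodophenol 11 (steps 5–6); 4-acetoxybenzaldehyde gives homoallylic alcohol 13 (step 7).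
Forward, union: ether 14 (step 8), tether oxidised to acid 17 (steps 9–10), chain joined at C8 (step 11), ring C closed (step 12), phenols released (steps 13–14).
Stereochemistry: C2'' is C4 of (R)-limonene and is never touched; C2 is set as R by a Keck allylation and inverted to S in the Mitsunobu step.

Key step: step 12

Remark on the chemistry: positions follow flavanone numbering (O1, C2–C4, C4a, C5–C8, C8a, side chain C1''–C6''), TBS is tert-butyldimethylsilyl, and it is assumed that in step 6 the hydroxyl para to iodine is silylated first, so the free hydroxyl of 11 is one of the two equivalent ones next to iodine.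

**Step 1**
Reactants: 1 (R)-(+)-limonene
Product: 4 (3R)-6-oxo-3-(prop-1-en-2-yl)heptanal, via limonene 1,2-oxide 2 (not isolated), via limonene-1,2-diol 3 (not isolated)
Conditions: mCPBA (1.0 equiv), CH2Cl2, 0 °C; then H5IO6, THF/H2O, 0 °C to rt
Reagents that add atoms: mCPBA (3-chloroperbenzoic acid), OOC(=O)c1cccc(Cl)c1; water, O
Why: Prilezhaev epoxidation should pick the trisubstituted ring alkene over the isopropenyl group, and periodic acid then hydrates the epoxide and cleaves the glycol (Malaprade cleavage), leaving the stereocenter (C4 of limonene, the later C2'') untouched.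

**Step 2**
Reactants: 4 (3R)-6-oxo-3-(prop-1-en-2-yl)heptanal
Product: 5 (3R)-6-oxo-3-(prop-1-en-2-yl)heptanoic acid
Conditions: NaClO2, NaH2PO4, 2-methyl-2-butene (excess), t-BuOH/H2O, 0 °C to rt
Reagents that add atoms: sodium chlorite, [Na+].[O-]Cl=O
Why: Pinnick oxidation converts the aldehyde into the acid in a weakly acidic buffer without touching the ketone, and the excess 2-methyl-2-butene intercepts hypochlorous acid before it can add to the isopropenyl group.

**Step 3**
Reactants: 5 (3R)-6-oxo-3-(prop-1-en-2-yl)heptanoic acid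
Product: 6 (3R)-6-methyl-3-(prop-1-en-2-yl)hept-6-enoic acid
Conditions: Ph3PCH3Br (3.2 equiv), KOt-Bu (4 equiv), THF, 0 °C to rt; acidic work-up
Reagents that add atoms: methyltriphenylphosphonium bromide, C[P+](c1ccccc1)(c1ccccc1)c1ccccc1.[Br-]
Why: Wittig methylenation of the methyl ketone with excess ylide tolerates the carboxylate, and the stereocenter is not alpha to either carbonyl, so it cannot epimerise.

**Step 4**
Reactants: 6 (3R)-6-methyl-3-(prop-1-en-2-yl)hept-6-enoic acid
Product: 8 (3S)-3-(iodomethyl)-2,6-dimethylhepta-1,6-diene, via Barton ester 7 (not isolated)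
Conditions: N-hydroxypyridine-2(1H)-thione, DCC, DMAP (cat.), CH2Cl2, 0 °C to rt, dark; then CHI3 (2 equiv), PhH, hν (tungsten lamp), rt
Reagents that add atoms: iodoform, IC(I)I
Why: Barton decarboxylative iodination, in which the O-acyl thiohydroxamate fragments under visible light to the primary radical and iodine abstraction from iodoform should outrun both the 1,2-vinyl shift and cyclisation onto the distal alkene, while no electrophilic iodine is present that could iodolactonise the acid; the stereocenter is next to, not at, the radical carbon (the S descriptor only reflects the new priority of CH2I).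

**Step 5**
Reactants: 9 phloroglucinol
Product: 10 2-iodobenzene-1,3,5-triol
Conditions: I2 (1.0 equiv), NaHCO3, THF/H2O, 0 °C
Reagents that add atoms: iodine, II
Why: Electrophilic aromatic iodination of the strongly activated ring should stop at the mono-iodide with one equivalent of iodine in buffered aqueous THF.

**Step 6**
Reactants: 10 2-iodobenzene-1,3,5-triol
Product: 11 2-iodo-3,5-bis[(tert-butyldimethylsilyl)oxy]phenol
Conditions: TBSCl (2.05 equiv), imidazole, DMF/CH2Cl2, −20 to 0 °C
Reagents that add atoms: tert-butyldimethylsilyl chloride, CC(C)(C)[Si](C)(C)Cl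
Why: Phenol silylation is governed by steric access, so the hydroxyl para to iodine should react first and then either of the two equivalent hydroxyls next to iodine, leaving the one free ortho hydroxyl that becomes O1; mono- and tris-silylated material is separated and recycled.

**Step 7**
Reactants: 12 4-formylphenyl acetate (4-acetoxybenzaldehyde)
Product: 13 4-[(1R)-1-hydroxybut-3-en-1-yl]phenyl acetate
Conditions: (R)-BINOL (20 mol%), Ti(OiPr)4 (10 mol%), 4 Å MS, allylSnBu3, CH2Cl2, −20 °C; aq. NaHCO3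
Reagents that add atoms: allyltributylstannane, C=CC[Sn](CCCC)(CCCC)CCCC
Why: Keck asymmetric allylation, in which the titanium–(R)-BINOL Lewis acid should direct the allylstannane to the Re face of the aldehyde and so set the carbinol centre as R, with the aryl acetate inert at −20 °C.

**Step 8**
Reactants: 11 2-iodo-3,5-bis[(tert-butyldimethylsilyl)oxy]phenol; 13 4-[(1R)-1-hydroxybut-3-en-1-yl]phenyl acetate
Product: 14 4-[(1S)-1-{2-iodo-3,5-bis[(tert-butyldimethylsilyl)oxy]phenoxy}but-3-en-1-yl]phenyl acetate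
Conditions: PPh3, DIAD, toluene, 0 °C to rt
Reagents that add atoms: none
Why: Mitsunobu etherification, in which the acidic ortho-iodophenol displaces the alkoxyphosphonium ion with SN2 inversion (R carbinol to S aryl ether, the later C2), the 4-acetoxy group keeping the benzylic carbon from ionising.

**Step 9**
Reactants: 14 4-[(1S)-1-{2-iodo-3,5-bis[(tert-butyldimethylsilyl)oxy]phenoxy}but-3-en-1-yl]phenyl acetate
Product: 16 4-[(1S)-1-{2-iodo-3,5-bis[(tert-butyldimethylsilyl)oxy]phenoxy}-3-oxopropyl]phenyl acetate, via 1,2-diol 15 (not isolated)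
Conditions: OsO4 (2 mol%), NaIO4 (4 equiv), 2,6-lutidine, dioxane/H2O, rt
Reagents that add atoms: osmium tetroxide (direct oxygen donor, catalytic), O=[Os](=O)(=O)=O; sodium periodate (terminal oxidant), [Na+].[O-]I(=O)(=O)=O
Why: Lemieux–Johnson oxidation (catalytic dihydroxylation, then periodate glycol cleavage, buffered by 2,6-lutidine) shortens the only alkene in the molecule to the aldehyde under near-neutral conditions that should avoid beta-elimination of the aryloxy group.

**Step 10**
Reactants: 16 4-[(1S)-1-{2-iodo-3,5-bis[(tert-butyldimethylsilyl)oxy]phenoxy}-3-oxopropyl]phenyl acetate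
Product: 17 (3S)-3-(4-acetoxyphenyl)-3-{2-iodo-3,5-bis[(tert-butyldimethylsilyl)oxy]phenoxy}propanoic acid
Conditions: NaClO2, NaH2PO4, 2-methyl-2-butene (excess), t-BuOH/H2O, 0 °C
Reagents that add atoms: sodium chlorite, [Na+].[O-]Cl=O
Why: Pinnick oxidation takes the aldehyde to the acid in a weakly acidic buffer in which retro-oxa-Michael loss of the phenol should not occur, and the scavenger protects the electron-rich arene from chlorination.

**Step 11**
Reactants: 17 (3S)-3-(4-acetoxyphenyl)-3-{2-iodo-3,5-bis[(tert-butyldimethylsilyl)oxy]phenoxy}propanoic acid; 8 (3S)-3-(iodomethyl)-2,6-dimethylhepta-1,6-diene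
Product: 22 (3S)-3-(4-acetoxyphenyl)-3-{2-[(2R)-5-methyl-2-(prop-1-en-2-yl)hex-5-en-1-yl]-3,5-bis[(tert-butyldimethylsilyl)oxy]phenoxy}propanoic acid, via trimethylsilyl ester 18 (not isolated), via alkyllithium 19 (not isolated), via alkylzinc chloride 20 (not isolated), via coupled trimethylsilyl ester 21 (not isolated)
Conditions: (a) 17, N,O-bis(trimethylsilyl)acetamide, THF, rt; (b) 8, t-BuLi (2.1 equiv), Et2O, −78 °C, then ZnCl2, THF, −78 °C to rt; (c) a + b, Pd(OAc)2 (5 mol%), SPhos (10 mol%), THF, 25 to 45 °C; aq. citric acid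
Reagents that add atoms: none
Why: Negishi cross-coupling, in which transient silylation masks the acid, iodine–lithium exchange at −78 °C and transmetalation to zinc give a primary alkylzinc without radical rearrangement, and the bulky biarylphosphine should drive oxidative addition of the hindered aryl iodide to zerovalent palladium and reductive elimination ahead of beta-hydride elimination; neither stereocenter takes part and aqueous work-up returns the free acid.

**Step 12**
Reactants: 22 (3S)-3-(4-acetoxyphenyl)-3-{2-[(2R)-5-methyl-2-(prop-1-en-2-yl)hex-5-en-1-yl]-3,5-bis[(tert-butyldimethylsilyl)oxy]phenoxy}propanoic acid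
Product: 24 4-[(2S)-5,7-bis[(tert-butyldimethylsilyl)oxy]-8-[(2R)-5-methyl-2-(prop-1-en-2-yl)hex-5-en-1-yl]-4-oxo-3,4-dihydro-2H-chromen-2-yl]phenyl acetate, via acid chloride 23 (not isolated)
Conditions: 1-chloro-N,N,2-trimethylprop-1-en-1-amine (Ghosez's reagent, 1.2 equiv), 2,6-di-tert-butyl-4-methylpyridine (2.5 equiv), CH2Cl2, 0 °C; then AgOTf (1.3 equiv), −78 to −30 °C, dark
Reagents that add atoms: none
Why: Ghosez's reagent turns the acid into acid chloride 23 without releasing HCl, AgOTf then abstracts chloride to give an acylium ion (as its triflate), which is attacked by C4a, the ring A carbon ortho to O1 and to the C5 silyloxy group and para to the C7 silyloxy group, and the hindered pyridine takes the proton from the arenium ion to restore aromaticity. The closest known reaction type is the intramolecular Friedel–Crafts acylation of 3-aryloxypropanoic acids to chroman-4-ones. Ring C closes by a 6-exo-trig attack of the arene on the acyl carbon, an intramolecular electrophilic aromatic substitution through a six-membered transition state. No stereocenter is formed; C2 should keep its S configuration because the 4-acetoxyphenyl group, the low temperature and the absence of free Brønsted acid disfavour ionisation of the benzylic C2–O1 bond, and C2'' is remote. Regioselectivity is fixed by the substrate, since the tether from O1 reaches only C4a (C8 carries the chain and C6 is out of reach), so neither the 6-alkyl isomer nor a chalcone can form. Chemoselectivity over the two 1,1-disubstituted alkenes rests on the non-nucleophilic base, which leaves no acid strong enough to protonate them, and on the speed of the six-membered closure onto the phloroglucinol-type ring.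

**Step 13**
Reactants: 24 4-[(2S)-5,7-bis[(tert-butyldimethylsilyl)oxy]-8-[(2R)-5-methyl-2-(prop-1-en-2-yl)hex-5-en-1-yl]-4-oxo-3,4-dihydro-2H-chromen-2-yl]phenyl acetate
Product: 25 4-[(2S)-5,7-dihydroxy-8-[(2R)-5-methyl-2-(prop-1-en-2-yl)hex-5-en-1-yl]-4-oxo-3,4-dihydro-2H-chromen-2-yl]phenyl acetate
Conditions: Et3N·3HF (excess), THF, 0 °C to rt
Reagents that add atoms: none
Why: Fluoride-mediated cleavage of the two aryl silyl ethers with weakly acidic Et3N·3HF avoids the basic conditions under which a flavanone opens to its chalcone and loses the C2 configuration, and should leave the aryl acetate and both alkenes alone.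

**Step 14**
Reactants: 25 4-[(2S)-5,7-dihydroxy-8-[(2R)-5-methyl-2-(prop-1-en-2-yl)hex-5-en-1-yl]-4-oxo-3,4-dihydro-2H-chromen-2-yl]phenyl acetate
Product: 26 remangiflavanone A
Conditions: NH4OAc, MeOH/H2O (4:1), rt
Reagents that add atoms: none
Why: Ammonium acetate in aqueous methanol solvolyses the aryl acetate under neutral conditions (mild deacetylation of phenyl acetates), so neither the C2 centre nor the alkenes should be at risk.

**Compound list**
1 | (R)-(+)-limonene | CC1=CC[C@@H](CC1)C(C)=C | starting material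
2 | (4R)-limonene 1,2-oxide, cis/trans mixture | CC12CC[C@H](CC1O2)C(C)=C | intermediate (not isolated)
3 | (4R)-1-methyl-4-(prop-1-en-2-yl)cyclohexane-1,2-diol, diastereomer mixture | CC1(O)CC[C@H](CC1O)C(C)=C | intermediate (not isolated)
4 | (3R)-6-oxo-3-(prop-1-en-2-yl)heptanal | CC(=O)CC[C@H](CC=O)C(C)=C | intermediate
5 | (3R)-6-oxo-3-(prop-1-en-2-yl)heptanoic acid | CC(=O)CC[C@H](CC(=O)O)C(C)=C | intermediate
6 | (3R)-6-methyl-3-(prop-1-en-2-yl)hept-6-enoic acid | C=C(C)CC[C@H](CC(=O)O)C(C)=C | intermediate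
7 | 2-thioxopyridin-1(2H)-yl (3R)-6-methyl-3-(prop-1-en-2-yl)hept-6-enoate (Barton ester) | C=C(C)CC[C@H](CC(=O)On1ccccc1=S)C(C)=C | intermediate (not isolated)
8 | (3S)-3-(iodomethyl)-2,6-dimethylhepta-1,6-diene | C=C(C)CC[C@H](CI)C(C)=C | intermediate
9 | phloroglucinol | Oc1cc(O)cc(O)c1 | starting material
10 | 2-iodobenzene-1,3,5-triol | Oc1cc(O)c(I)c(O)c1 | intermediate
11 | 2-iodo-3,5-bis[(tert-butyldimethylsilyl)oxy]phenol | Oc1cc(O[Si](C)(C)C(C)(C)C)cc(O[Si](C)(C)C(C)(C)C)c1I | intermediate
12 | 4-formylphenyl acetate | CC(=O)Oc1ccc(C=O)cc1 | starting material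
13 | 4-[(1R)-1-hydroxybut-3-en-1-yl]phenyl acetate | CC(=O)Oc1ccc(cc1)[C@H](O)CC=C | intermediate
14 | 4-[(1S)-1-{2-iodo-3,5-bis[(tert-butyldimethylsilyl)oxy]phenoxy}but-3-en-1-yl]phenyl acetate | CC(=O)Oc1ccc(cc1)[C@@H](Oc1cc(O[Si](C)(C)C(C)(C)C)cc(O[Si](C)(C)C(C)(C)C)c1I)CC=C | intermediate
15 | 4-[(1S)-3,4-dihydroxy-1-{2-iodo-3,5-bis[(tert-butyldimethylsilyl)oxy]phenoxy}butyl]phenyl acetate, both C3 epimers | CC(=O)Oc1ccc(cc1)[C@@H](Oc1cc(O[Si](C)(C)C(C)(C)C)cc(O[Si](C)(C)C(C)(C)C)c1I)CC(O)CO | intermediate (not isolated)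
16 | 4-[(1S)-1-{2-iodo-3,5-bis[(tert-butyldimethylsilyl)oxy]phenoxy}-3-oxopropyl]phenyl acetate | CC(=O)Oc1ccc(cc1)[C@@H](Oc1cc(O[Si](C)(C)C(C)(C)C)cc(O[Si](C)(C)C(C)(C)C)c1I)CC=O | intermediate
17 | (3S)-3-(4-acetoxyphenyl)-3-{2-iodo-3,5-bis[(tert-butyldimethylsilyl)oxy]phenoxy}propanoic acid | CC(=O)Oc1ccc(cc1)[C@@H](Oc1cc(O[Si](C)(C)C(C)(C)C)cc(O[Si](C)(C)C(C)(C)C)c1I)CC(=O)O | intermediate
18 | trimethylsilyl (3S)-3-(4-acetoxyphenyl)-3-{2-iodo-3,5-bis[(tert-butyldimethylsilyl)oxy]phenoxy}propanoate | CC(=O)Oc1ccc(cc1)[C@@H](Oc1cc(O[Si](C)(C)C(C)(C)C)cc(O[Si](C)(C)C(C)(C)C)c1I)CC(=O)O[Si](C)(C)C | intermediate (not isolated)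
19 | [(2S)-5-methyl-2-(prop-1-en-2-yl)hex-5-en-1-yl]lithium | [Li]C[C@@H](CCC(C)=C)C(C)=C | intermediate (not isolated)
20 | chlorido[(2S)-5-methyl-2-(prop-1-en-2-yl)hex-5-en-1-yl]zinc | Cl[Zn]C[C@@H](CCC(C)=C)C(C)=C | intermediate (not isolated)
21 | trimethylsilyl (3S)-3-(4-acetoxyphenyl)-3-{2-[(2R)-5-methyl-2-(prop-1-en-2-yl)hex-5-en-1-yl]-3,5-bis[(tert-butyldimethylsilyl)oxy]phenoxy}propanoate | C=C(C)CC[C@H](Cc1c(O[Si](C)(C)C(C)(C)C)cc(O[Si](C)(C)C(C)(C)C)cc1O[C@H](c1ccc(OC(C)=O)cc1)CC(=O)O[Si](C)(C)C)C(=C)C | intermediate (not isolated)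
22 | (3S)-3-(4-acetoxyphenyl)-3-{2-[(2R)-5-methyl-2-(prop-1-en-2-yl)hex-5-en-1-yl]-3,5-bis[(tert-butyldimethylsilyl)oxy]phenoxy}propanoic acid | C=C(C)CC[C@H](Cc1c(O[Si](C)(C)C(C)(C)C)cc(O[Si](C)(C)C(C)(C)C)cc1O[C@H](c1ccc(OC(C)=O)cc1)CC(=O)O)C(=C)C | intermediate (key-step precursor)
23 | (3S)-3-(4-acetoxyphenyl)-3-{2-[(2R)-5-methyl-2-(prop-1-en-2-yl)hex-5-en-1-yl]-3,5-bis[(tert-butyldimethylsilyl)oxy]phenoxy}propanoyl chloride | C=C(C)CC[C@H](Cc1c(O[Si](C)(C)C(C)(C)C)cc(O[Si](C)(C)C(C)(C)C)cc1O[C@H](c1ccc(OC(C)=O)cc1)CC(=O)Cl)C(=C)C | intermediate (not isolated)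
24 | 4-[(2S)-5,7-bis[(tert-butyldimethylsilyl)oxy]-8-[(2R)-5-methyl-2-(prop-1-en-2-yl)hex-5-en-1-yl]-4-oxo-3,4-dihydro-2H-chromen-2-yl]phenyl acetate | C=C(C)CC[C@H](Cc1c(O[Si](C)(C)C(C)(C)C)cc(O[Si](C)(C)C(C)(C)C)c2c1O[C@H](c1ccc(OC(C)=O)cc1)CC2=O)C(=C)C | intermediate (key-step product)
25 | 4-[(2S)-5,7-dihydroxy-8-[(2R)-5-methyl-2-(prop-1-en-2-yl)hex-5-en-1-yl]-4-oxo-3,4-dihydro-2H-chromen-2-yl]phenyl acetate | C=C(C)CC[C@H](Cc1c(O)cc(O)c2c1O[C@H](c1ccc(OC(C)=O)cc1)CC2=O)C(=C)C | intermediate
26 | remangiflavanone A, (2S)-5,7-dihydroxy-2-(4-hydroxyphenyl)-8-[(2R)-5-methyl-2-(prop-1-en-2-yl)hex-5-en-1-yl]-2,3-dihydro-4H-chromen-4-one | C=C(C)CC[C@H](Cc1c(O)cc(O)c2c1O[C@H](c1ccc(O)cc1)CC2=O)C(=C)C | target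

**Step count and risks**
Total: 14 steps. Longest linear sequence: 9 steps (5, 6, 8, 9, 10, 11, 12, 13, 14).

Step 11 (Negishi coupling). The arylpalladium iodide is flanked by a silyl ether and the branched benzylic ether, so transmetalation may be slow; protodeiodination of the arene and beta-hydride elimination of the alkyl group could then take over, and the transient silyl ester may be lost. The fallback changes the order of ring closure and coupling and sets out from 17. The acid is converted with Ghosez's reagent into (3S)-3-(4-acetoxyphenyl)-3-{2-iodo-3,5-bis[(tert-butyldimethylsilyl)oxy]phenoxy}propanoyl chloride F1. F1 is cyclised with AgOTf and 2,6-di-tert-butyl-4-methylpyridine as in step 12 (no alkene is present at this stage) to the 8-iodoflavanone 4-[(2S)-5,7-bis[(tert-butyldimethylsilyl)oxy]-8-iodo-4-oxo-3,4-dihydro-2H-chromen-2-yl]phenyl acetate F2, in which O1 is tied back into ring C and no carboxyl group remains. Negishi coupling of F2 with alkylzinc chloride 20 under the catalyst of step 11 then gives 24, where the route is rejoined.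

Step 12 (ring C closure). Silver-assisted ionisation of the benzylic C2–O1 bond could erode the C2 configuration or expel the phenol, and the acylium ion could be diverted to an alkene if attack at the crowded C4a is slow. The fallback replaces the acylium ion by a milder iminium electrophile (intramolecular Vilsmeier–Haack-type acylation) and sets out from 22. Acid chloride 23 is quenched with N,N-dimethyltrimethylsilylamine to give (3S)-3-(4-acetoxyphenyl)-3-{2-[(2R)-5-methyl-2-(prop-1-en-2-yl)hex-5-en-1-yl]-3,5-bis[(tert-butyldimethylsilyl)oxy]phenoxy}-N,N-dimethylpropanamide F3. Activation with Tf2O and 2-fluoropyridine in CH2Cl2 at −78 to 0 °C should lead, by attack of C4a, to the cyclic N-[(2S)-2-(4-acetoxyphenyl)-5,7-bis[(tert-butyldimethylsilyl)oxy]-8-[(2R)-5-methyl-2-(prop-1-en-2-yl)hex-5-en-1-yl]-2,3-dihydro-4H-chromen-4-ylidene]-N-methylmethanaminium triflate F4. Hydrolysis of F4 with aqueous NaHCO3 gives 24.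

Step 8 (Mitsunobu etherification). The alkoxyphosphonium ion of 13 has allylic beta-hydrogens, so E2 elimination to the 1-arylbutadiene may compete with substitution by the hindered phenoxide. The fallback changes the tether to a protected 1,3-diol, which has no allylic hydrogens and reaches the acid level by alcohol oxidation instead of alkene cleavage; it sets out from 13. Ozonolysis (O3, CH2Cl2, −78 °C; PPh3) gives (3R)-3-(4-acetoxyphenyl)-3-hydroxypropanal F5 (not isolated), which NaBH(OAc)3 in AcOH reduces to 4-[(1R)-1,3-dihydroxypropyl]phenyl acetate F6. TBSCl and imidazole at 0 °C silylate the primary hydroxyl to 4-[(1R)-3-{[tert-butyl(dimethyl)silyl]oxy}-1-hydroxypropyl]phenyl acetate F7. Mitsunobu reaction of F7 with 11 gives 4-[(1S)-3-{[tert-butyl(dimethyl)silyl]oxy}-1-{2-iodo-3,5-bis[(tert-butyldimethylsilyl)oxy]phenoxy}propyl]phenyl acetate F8. Camphorsulfonic acid (cat.) in MeOH at 0 °C removes only the alkyl silyl ether to give 4-[(1S)-3-hydroxy-1-{2-iodo-3,5-bis[(tert-butyldimethylsilyl)oxy]phenoxy}propyl]phenyl acetate F9, and Dess–Martin periodinane oxidises F9 to 16, where the route is rejoined.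

**Further compounds**
F1 | step 11 | (3S)-3-(4-acetoxyphenyl)-3-{2-iodo-3,5-bis[(tert-butyldimethylsilyl)oxy]phenoxy}propanoyl chloride | CC(=O)Oc1ccc(cc1)[C@@H](Oc1cc(O[Si](C)(C)C(C)(C)C)cc(O[Si](C)(C)C(C)(C)C)c1I)CC(=O)Cl
F2 | step 11 | 4-[(2S)-5,7-bis[(tert-butyldimethylsilyl)oxy]-8-iodo-4-oxo-3,4-dihydro-2H-chromen-2-yl]phenyl acetate | CC(=O)Oc1ccc(cc1)[C@@H]1CC(=O)c2c(O[Si](C)(C)C(C)(C)C)cc(O[Si](C)(C)C(C)(C)C)c(I)c2O1
F3 | step 12 | (3S)-3-(4-acetoxyphenyl)-3-{2-[(2R)-5-methyl-2-(prop-1-en-2-yl)hex-5-en-1-yl]-3,5-bis[(tert-butyldimethylsilyl)oxy]phenoxy}-N,N-dimethylpropanamide | C=C(C)CC[C@H](Cc1c(O[Si](C)(C)C(C)(C)C)cc(O[Si](C)(C)C(C)(C)C)cc1O[C@H](c1ccc(OC(C)=O)cc1)CC(=O)N(C)C)C(=C)C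
F4 | step 12 | N-[(2S)-2-(4-acetoxyphenyl)-5,7-bis[(tert-butyldimethylsilyl)oxy]-8-[(2R)-5-methyl-2-(prop-1-en-2-yl)hex-5-en-1-yl]-2,3-dihydro-4H-chromen-4-ylidene]-N-methylmethanaminium triflate | C=C(C)CC[C@H](Cc1c(O[Si](C)(C)C(C)(C)C)cc(O[Si](C)(C)C(C)(C)C)c2c1O[C@H](c1ccc(OC(C)=O)cc1)CC2=[N+](C)C)C(=C)C.[O-]S(=O)(=O)C(F)(F)F
F5 | step 8 | (3R)-3-(4-acetoxyphenyl)-3-hydroxypropanal | CC(=O)Oc1ccc(cc1)[C@H](O)CC=O
F6 | step 8 | 4-[(1R)-1,3-dihydroxypropyl]phenyl acetate | CC(=O)Oc1ccc(cc1)[C@H](O)CCO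
F7 | step 8 | 4-[(1R)-3-{[tert-butyl(dimethyl)silyl]oxy}-1-hydroxypropyl]phenyl acetate | CC(=O)Oc1ccc(cc1)[C@H](O)CCO[Si](C)(C)C(C)(C)C
F8 | step 8 | 4-[(1S)-3-{[tert-butyl(dimethyl)silyl]oxy}-1-{2-iodo-3,5-bis[(tert-butyldimethylsilyl)oxy]phenoxy}propyl]phenyl acetate | CC(=O)Oc1ccc(cc1)[C@@H](Oc1cc(O[Si](C)(C)C(C)(C)C)cc(O[Si](C)(C)C(C)(C)C)c1I)CCO[Si](C)(C)C(C)(C)C
F9 | step 8 | 4-[(1S)-3-hydroxy-1-{2-iodo-3,5-bis[(tert-butyldimethylsilyl)oxy]phenoxy}propyl]phenyl acetate | CC(=O)Oc1ccc(cc1)[C@@H](Oc1cc(O[Si](C)(C)C(C)(C)C)cc(O[Si](C)(C)C(C)(C)C)c1I)CCO
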